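The rate constants are invented; the run is a simulation.

By the reckoning that follows, equal charges of substrate and reagent miss the mark in this flask. At the mark the free substrate left is 0.00650 M. The tail clock, the reciprocal of k3 times the substrate charged times that left amount, is the time equal charges take to fall there with by-product near the charge. It is 93.5 min, longer than the run.

    substrate + by-product ⇌ idle adduct, settled at all times (K1 = 2.3 M⁻¹)
    substrate + reagent → product + by-product (k2 = 2.23 × 10⁻⁴ M⁻¹ s⁻¹)
    substrate + reagent + by-product → product + 2 by-product (k3 = 0.211 M⁻² s⁻¹)

substrate 0.13 M; time 80 min

- the concentration of reagent at which the part of the substrate that has reacted at 80 min is just 95%, in M

- amounts and yields of by-product count idle adduct too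
- the amount of reagent is what is sought; it is there from the start
- what has gone from substrate into another species counts as reacted, even if it can come back
- run time (flask): 80 min

By hand, working with what is left: the direct route merely seeds the by-product route, since the by-product at which both run equally, 0.00106 M, lies far below the charge. By-product is then taken to grow exponentially at k3 times the two charges, and the climb from seed to charge is reckoned as a lag of 22.5 min. The tail must fit the remainder, 0.615 of the clock. An excess of reagent, u times the left amount, shortens the clock by the factor ln(one plus u) over u. At u = 1.50 that factor is 0.611, so the first committed charge is 0.140 M.

The weak link is the idle adduct. Substrate near the charge holds by-product back in the lag, and by-product near the charge holds substrate back in the tail, both by the factor 1.30. The lag stretches to 29.2 min. The clock stays, but the excess now counts against the left amount times that factor. The remainder is 0.543 of the clock, and u = 2 gives 0.549, so the reckoning ends at 0.147 M.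

The forecast is 0.146 M: “the slow start and the reagent-starved finish set the time”.

The simulation gives 0.146 M.

In the flask at that charge, at 80.0 min, the by-product route spends reagent 110 times as fast as the direct route, and the half-life of substrate is 19 min by the first against 36 h by the second. The flask with a fifth less reagent, 0.117 M, has reagent as limiting reagent under the 0.13 M of substrate; the stretched lag plus the clock for its left part, lengthened by its negative excess, comes to 69.5 min, less than the 80 min at which that flask stands at 84.0% reacted.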